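## Retrosynthetic overview

1. Key disconnection C2-C3: an asymmetric carbonyl allylation (allylboration) joins fragment A, 3,5-bis(benzyloxy)phenylacetaldehyde (arene plus C1-C2), to allyl fragment B (C3-C5) and sets C2 (R).
2. C4=C5-C6: cross metathesis of the silyl-protected homoallylic alcohol with methyl acrylate, followed by reduction and iodination, gives an (E)-allylic iodide.
3. C6-C7: auxiliary-controlled alkylation of an O-benzyl glycolate imide with that iodide sets C7 (R). C8-C9 comes from a Weinreb amide and pentylmagnesium bromide.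
4. End game: TBS is exchanged for acetate at C2, then one neutral hydrogenation saturates C4=C5 and frees the three benzyl-protected hydroxyls.
5. Rings: none is formed. The only ring, the resorcinol arene, is bought in methyl 3,5-dihydroxyphenylacetate.

Assumption: the SMILES is read as (2R,7R)-1-(3,5-dihydroxyphenyl)-7-hydroxy-8-oxotridecan-2-yl acetate, with the chain numbered from C1 (benzylic CH2) to C13 (terminal CH3).

## Route

Step 1
Reactants: 1 methyl 2-(3,5-dihydroxyphenyl)acetate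
Product: 2 methyl 2-[3,5-bis(benzyloxy)phenyl]acetate
Conditions: BnBr (2.4 equiv), K2CO3, DMF, 50 °C
Reagents that add atoms: benzyl bromide, BrCc1ccccc1
Why: Williamson ether synthesis, in which the phenoxides displace bromide by SN2 while the weak carbonate base leaves the ester and its alpha-CH2 alone.

Step 2
Reactants: 2 methyl 2-[3,5-bis(benzyloxy)phenyl]acetate
Product: 3 2-[3,5-bis(benzyloxy)phenyl]ethan-1-ol
Conditions: LiAlH4, THF, 0 °C
Reagents that add atoms: none
Why: Hydride reduction of the ester goes cleanly to the primary alcohol, avoids the over-reduction risk of a direct ester-to-aldehyde reduction, and leaves the benzyl ethers untouched.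

Step 3
Reactants: 3 2-[3,5-bis(benzyloxy)phenyl]ethan-1-ol
Product: 4 2-[3,5-bis(benzyloxy)phenyl]acetaldehyde (fragment A)
Conditions: Dess-Martin periodinane, CH2Cl2, 0 °C to rt; used at once after a short silica plug
Reagents that add atoms: none
Why: Dess-Martin oxidation stops at the aldehyde under nearly neutral conditions, which keeps the enolisable arylacetaldehyde from self-aldolising.

Step 4
Reactants: 4 2-[3,5-bis(benzyloxy)phenyl]acetaldehyde (fragment A); 5 (+)-B-chlorodiisopinocampheylborane, (+)-Ipc2BCl, the enantiomer made from (-)-alpha-pinene; 6 allylmagnesium bromide (fragment B)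
Product: 9 (2R)-1-[3,5-bis(benzyloxy)phenyl]pent-4-en-2-ol, via B-allyldiisopinocampheylborane 7 (not isolated), via homoallyl diisopinocampheylborinate 8 (not isolated)
Conditions: 5 + 6, Et2O, -78 °C to rt; then 4, Et2O, -78 °C; then NaOH, H2O2, 0 °C to rt
Reagents that add atoms: none
Why: Key step, a Brown asymmetric allylboration (carbonyl allylation) through a closed chair transition state in which the isopinocampheyl groups of the (-)-alpha-pinene series steer the allyl group onto the Re face of 4, forming C2-C3 and setting C2 as R (about 90-95% ee expected), while the fast non-basic addition at -78 °C outruns enolisation.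

Step 5
Reactants: 9 (2R)-1-[3,5-bis(benzyloxy)phenyl]pent-4-en-2-ol
Product: 10 tert-butyl{[(2R)-1-[3,5-bis(benzyloxy)phenyl]pent-4-en-2-yl]oxy}dimethylsilane
Conditions: TBSCl, imidazole, DMF, rt
Reagents that add atoms: tert-butyldimethylsilyl chloride, CC(C)(C)[Si](C)(C)Cl
Why: Imidazole-promoted silylation masks the C2 hydroxyl with a group that survives the hydride, enolate, aluminium amide and Grignard steps, and the C-O bond at C2 is not broken.

Step 6
Reactants: 10 tert-butyl{[(2R)-1-[3,5-bis(benzyloxy)phenyl]pent-4-en-2-yl]oxy}dimethylsilane; 11 methyl acrylate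
Product: 12 methyl (2E,5R)-6-[3,5-bis(benzyloxy)phenyl]-5-[(tert-butyldimethylsilyl)oxy]hex-2-enoate
Conditions: 11 (5 equiv), second-generation Hoveyda-Grubbs catalyst (H2IMes)Cl2Ru=CH(2-i-PrOC6H4) (3 mol %), CH2Cl2, 40 °C
Reagents that add atoms: none
Why: Olefin cross metathesis between a reactive type 1 terminal alkene and the electron-poor type 2 acrylate is selective for the (E)-cross product, because the acrylate hardly homodimerises.

Step 7
Reactants: 12 methyl (2E,5R)-6-[3,5-bis(benzyloxy)phenyl]-5-[(tert-butyldimethylsilyl)oxy]hex-2-enoate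
Product: 13 (2E,5R)-6-[3,5-bis(benzyloxy)phenyl]-5-[(tert-butyldimethylsilyl)oxy]hex-2-en-1-ol
Conditions: i-Bu2AlH (2.5 equiv), CH2Cl2, -78 °C
Reagents that add atoms: none
Why: 1,2-Reduction of the enoate with the aluminium hydride gives the allylic alcohol without conjugate reduction or loss of the silyl ether.

Step 8
Reactants: 13 (2E,5R)-6-[3,5-bis(benzyloxy)phenyl]-5-[(tert-butyldimethylsilyl)oxy]hex-2-en-1-ol
Product: 14 tert-butyl{[(2R,4E)-1-[3,5-bis(benzyloxy)phenyl]-6-iodohex-4-en-2-yl]oxy}dimethylsilane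
Conditions: I2, PPh3, imidazole, CH2Cl2, 0 °C, dark; used directly
Reagents that add atoms: iodine, II
Why: Appel-type iodination turns the primary allylic alcohol into the iodide by SN2 at the alkoxyphosphonium stage, with the E geometry kept.

Step 9
Reactants: 15 (4S)-4-benzyl-1,3-oxazolidin-2-one; 16 (benzyloxy)acetyl chloride
Product: 18 (4S)-4-benzyl-3-[(benzyloxy)acetyl]-1,3-oxazolidin-2-one, via N-lithio oxazolidinone 17 (not isolated)
Conditions: n-BuLi, THF, -78 °C; then 16, -78 to 0 °C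
Reagents that add atoms: none
Why: N-Acylation of the lithiated auxiliary with the acid chloride is a standard, high-yielding imide synthesis that does not touch the auxiliary stereocentre.

Step 10
Reactants: 18 (4S)-4-benzyl-3-[(benzyloxy)acetyl]-1,3-oxazolidin-2-one; 14 tert-butyl{[(2R,4E)-1-[3,5-bis(benzyloxy)phenyl]-6-iodohex-4-en-2-yl]oxy}dimethylsilane
Product: 20 (4S)-4-benzyl-3-[(2R,4E,7R)-2-(benzyloxy)-8-[3,5-bis(benzyloxy)phenyl]-7-[(tert-butyldimethylsilyl)oxy]oct-4-enoyl]-1,3-oxazolidin-2-one, via sodium Z-enolate 19 (not isolated)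
Conditions: 18 (1.5 equiv), NaN(SiMe3)2, THF, -78 °C; then 14, -78 to -45 °C
Reagents that add atoms: none
Why: Evans-type asymmetric alkylation of a glycolate imide, in which the benzyl group of the auxiliary shields one face of the sodium-chelated Z-enolate so the reactive allylic iodide attacks by SN2 from the open face, forming C6-C7 and setting C7 as R (dr above 95:5, minor isomer removed by chromatography).

Step 11
Reactants: 20 (4S)-4-benzyl-3-[(2R,4E,7R)-2-(benzyloxy)-8-[3,5-bis(benzyloxy)phenyl]-7-[(tert-butyldimethylsilyl)oxy]oct-4-enoyl]-1,3-oxazolidin-2-one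
Product: 21 (2R,4E,7R)-2-(benzyloxy)-8-[3,5-bis(benzyloxy)phenyl]-7-[(tert-butyldimethylsilyl)oxy]-N-methoxy-N-methyloct-4-enamide
Conditions: MeONHMe·HCl, AlMe3, CH2Cl2, 0 °C to rt
Reagents that add atoms: N,O-dimethylhydroxylamine hydrochloride, CNOC.Cl
Why: Weinreb transamidation with the aluminium amide attacks the activated, unhindered alpha-alkoxy exocyclic carbonyl, releases the auxiliary, and is non-basic enough to leave C7 intact.

Step 12
Reactants: 21 (2R,4E,7R)-2-(benzyloxy)-8-[3,5-bis(benzyloxy)phenyl]-7-[(tert-butyldimethylsilyl)oxy]-N-methoxy-N-methyloct-4-enamide; 22 pentylmagnesium bromide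
Product: 24 (7R,9E,12R)-7-(benzyloxy)-13-[3,5-bis(benzyloxy)phenyl]-12-[(tert-butyldimethylsilyl)oxy]tridec-9-en-6-one, via magnesium-chelated tetrahedral adduct 23 (not isolated)
Conditions: 22 (C5H11MgBr, 2 equiv), THF, -78 to 0 °C; aqueous quench
Reagents that add atoms: none
Why: Weinreb ketone synthesis, in which the chelated tetrahedral adduct survives until the quench, so only one pentyl group adds and the alpha-alkoxy centre C7 is not enolised.

Step 13
Reactants: 24 (7R,9E,12R)-7-(benzyloxy)-13-[3,5-bis(benzyloxy)phenyl]-12-[(tert-butyldimethylsilyl)oxy]tridec-9-en-6-one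
Product: 25 (7R,9E,12R)-7-(benzyloxy)-13-[3,5-bis(benzyloxy)phenyl]-12-hydroxytridec-9-en-6-one
Conditions: HF·pyridine, THF, 0 °C to rt
Reagents that add atoms: none
Why: Fluoride-driven desilylation under mildly acidic buffered conditions frees only the C2 hydroxyl and avoids the basic medium that could epimerise the alpha-benzyloxy ketone.

Step 14
Reactants: 25 (7R,9E,12R)-7-(benzyloxy)-13-[3,5-bis(benzyloxy)phenyl]-12-hydroxytridec-9-en-6-one
Product: 26 (2R,4E,7R)-7-(benzyloxy)-1-[3,5-bis(benzyloxy)phenyl]-8-oxotridec-4-en-2-yl acetate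
Conditions: Ac2O, pyridine, DMAP (cat.), CH2Cl2, 0 °C to rt
Reagents that add atoms: acetic anhydride, CC(=O)OC(C)=O
Why: DMAP-catalysed acetylation hits the only free hydroxyl and keeps the C2 configuration because the C-O bond is not broken.

Step 15
Reactants: 26 (2R,4E,7R)-7-(benzyloxy)-1-[3,5-bis(benzyloxy)phenyl]-8-oxotridec-4-en-2-yl acetate
Product: 27 (2R,7R)-1-(3,5-dihydroxyphenyl)-7-hydroxy-8-oxotridecan-2-yl acetate (target)
Conditions: H2 (1 atm), Pd/C (10 wt %), EtOAc, rt
Reagents that add atoms: none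
Why: Catalytic hydrogenation and hydrogenolysis in one neutral operation saturates C4=C5 and cleaves the three benzyl ethers, while the dialkyl ketone, the acetate and both stereocentres are left as they are and the alpha-ketol never meets acid or base.

## Compound list

1 | methyl 2-(3,5-dihydroxyphenyl)acetate | COC(=O)Cc1cc(O)cc(O)c1 | starting material
2 | methyl 2-[3,5-bis(benzyloxy)phenyl]acetate | COC(=O)Cc1cc(OCc2ccccc2)cc(OCc2ccccc2)c1 | intermediate
3 | 2-[3,5-bis(benzyloxy)phenyl]ethan-1-ol | OCCc1cc(OCc2ccccc2)cc(OCc2ccccc2)c1 | intermediate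
4 | 2-[3,5-bis(benzyloxy)phenyl]acetaldehyde | O=CCc1cc(OCc2ccccc2)cc(OCc2ccccc2)c1 | intermediate
5 | (+)-B-chlorodiisopinocampheylborane, (-)-alpha-pinene series | ClB([C@H]1C[C@H]2C[C@@H]([C@@H]1C)C2(C)C)[C@H]1C[C@H]2C[C@@H]([C@@H]1C)C2(C)C | starting material
6 | allylmagnesium bromide | C=CC[Mg]Br | starting material
7 | B-allyldiisopinocampheylborane, (-)-alpha-pinene series | C=CCB([C@H]1C[C@H]2C[C@@H]([C@@H]1C)C2(C)C)[C@H]1C[C@H]2C[C@@H]([C@@H]1C)C2(C)C | intermediate
8 | (2R)-1-[3,5-bis(benzyloxy)phenyl]pent-4-en-2-yl diisopinocampheylborinate | C=CC[C@H](Cc1cc(OCc2ccccc2)cc(OCc2ccccc2)c1)OB([C@H]1C[C@H]2C[C@@H]([C@@H]1C)C2(C)C)[C@H]1C[C@H]2C[C@@H]([C@@H]1C)C2(C)C | intermediate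
9 | (2R)-1-[3,5-bis(benzyloxy)phenyl]pent-4-en-2-ol | C=CC[C@H](Cc1cc(OCc2ccccc2)cc(OCc2ccccc2)c1)O | intermediate
10 | tert-butyl{[(2R)-1-[3,5-bis(benzyloxy)phenyl]pent-4-en-2-yl]oxy}dimethylsilane | C=CC[C@H](Cc1cc(OCc2ccccc2)cc(OCc2ccccc2)c1)O[Si](C)(C)C(C)(C)C | intermediate
11 | methyl acrylate | C=CC(=O)OC | starting material
12 | methyl (2E,5R)-6-[3,5-bis(benzyloxy)phenyl]-5-[(tert-butyldimethylsilyl)oxy]hex-2-enoate | COC(=O)/C=C/C[C@H](Cc1cc(OCc2ccccc2)cc(OCc2ccccc2)c1)O[Si](C)(C)C(C)(C)C | intermediate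
13 | (2E,5R)-6-[3,5-bis(benzyloxy)phenyl]-5-[(tert-butyldimethylsilyl)oxy]hex-2-en-1-ol | OC/C=C/C[C@H](Cc1cc(OCc2ccccc2)cc(OCc2ccccc2)c1)O[Si](C)(C)C(C)(C)C | intermediate
14 | tert-butyl{[(2R,4E)-1-[3,5-bis(benzyloxy)phenyl]-6-iodohex-4-en-2-yl]oxy}dimethylsilane | IC/C=C/C[C@H](Cc1cc(OCc2ccccc2)cc(OCc2ccccc2)c1)O[Si](C)(C)C(C)(C)C | intermediate
15 | (4S)-4-benzyl-1,3-oxazolidin-2-one | O=C1N[C@@H](Cc2ccccc2)CO1 | starting material
16 | (benzyloxy)acetyl chloride | O=C(Cl)COCc1ccccc1 | starting material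
17 | lithium salt of (4S)-4-benzyl-1,3-oxazolidin-2-one | [Li]N1[C@@H](Cc2ccccc2)COC1=O | intermediate
18 | (4S)-4-benzyl-3-[(benzyloxy)acetyl]-1,3-oxazolidin-2-one | O=C(COCc1ccccc1)N1[C@@H](Cc2ccccc2)COC1=O | intermediate
19 | sodium (Z)-enolate of 18 | [Na+].[O-]/C(=C\OCc1ccccc1)N1[C@@H](Cc2ccccc2)COC1=O | intermediate
20 | (4S)-4-benzyl-3-[(2R,4E,7R)-2-(benzyloxy)-8-[3,5-bis(benzyloxy)phenyl]-7-[(tert-butyldimethylsilyl)oxy]oct-4-enoyl]-1,3-oxazolidin-2-one | O=C1OC[C@H](Cc2ccccc2)N1C(=O)[C@H](OCc1ccccc1)C/C=C/C[C@H](Cc1cc(OCc2ccccc2)cc(OCc2ccccc2)c1)O[Si](C)(C)C(C)(C)C | intermediate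
21 | (2R,4E,7R)-2-(benzyloxy)-8-[3,5-bis(benzyloxy)phenyl]-7-[(tert-butyldimethylsilyl)oxy]-N-methoxy-N-methyloct-4-enamide | CON(C)C(=O)[C@H](OCc1ccccc1)C/C=C/C[C@H](Cc1cc(OCc2ccccc2)cc(OCc2ccccc2)c1)O[Si](C)(C)C(C)(C)C | intermediate
22 | pentylmagnesium bromide | CCCCC[Mg]Br | starting material
23 | bromomagnesium alkoxide of the tetrahedral adduct of 21 and 22 (new carbon centre unassigned) | CCCCCC(O[Mg]Br)(N(C)OC)[C@H](OCc1ccccc1)C/C=C/C[C@H](Cc1cc(OCc2ccccc2)cc(OCc2ccccc2)c1)O[Si](C)(C)C(C)(C)C | intermediate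
24 | (7R,9E,12R)-7-(benzyloxy)-13-[3,5-bis(benzyloxy)phenyl]-12-[(tert-butyldimethylsilyl)oxy]tridec-9-en-6-one | CCCCCC(=O)[C@H](OCc1ccccc1)C/C=C/C[C@H](Cc1cc(OCc2ccccc2)cc(OCc2ccccc2)c1)O[Si](C)(C)C(C)(C)C | intermediate
25 | (7R,9E,12R)-7-(benzyloxy)-13-[3,5-bis(benzyloxy)phenyl]-12-hydroxytridec-9-en-6-one | CCCCCC(=O)[C@H](OCc1ccccc1)C/C=C/C[C@H](Cc1cc(OCc2ccccc2)cc(OCc2ccccc2)c1)O | intermediate
26 | (2R,4E,7R)-7-(benzyloxy)-1-[3,5-bis(benzyloxy)phenyl]-8-oxotridec-4-en-2-yl acetate | CCCCCC(=O)[C@H](OCc1ccccc1)C/C=C/C[C@H](Cc1cc(OCc2ccccc2)cc(OCc2ccccc2)c1)OC(C)=O | intermediate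
27 | (2R,7R)-1-(3,5-dihydroxyphenyl)-7-hydroxy-8-oxotridecan-2-yl acetate | CCCCCC(=O)[C@H](O)CCCC[C@H](Cc1cc(O)cc(O)c1)OC(C)=O | target

## Step count and risks

Total step count: 15.
Longest linear sequence: 14 steps, from 1 to 27 through steps 1-8 and 10-15. Step 9 is the side branch.

**Step 4, allylboration of 4.** The arylacetaldehyde enolises and self-condenses easily, and this aldehyde class gives somewhat lower ee than simple aldehydes. The fallback sets out from 4 and comes back at 9. Methylenation of 4 with Ph3P=CH2 (Ph3PCH3Br, NaN(SiMe3)2, THF, -78 to 0 °C) gives 1-allyl-3,5-bis(benzyloxy)benzene F1. mCPBA in CH2Cl2 then gives racemic 2-[3,5-bis(benzyloxy)benzyl]oxirane F2. Hydrolytic kinetic resolution with (S,S)-(salen)Co(OAc) (trivalent cobalt, 0.5 mol %) and 0.55 equiv of water leaves (S)-2-[3,5-bis(benzyloxy)benzyl]oxirane F3 in over 99% ee. CH2=CHMgBr with catalytic CuI (THF, -40 °C) opens F3 at the terminal carbon and gives 9 without touching the stereocentre.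

**Step 10, alkylation with the elaborate iodide 14.** The glycolate enolate decomposes above about -40 °C, and the sensitive iodide has to be the limiting partner. The fallback sets out from 18 (together with 10) and comes back at 24.
- Enolate 19 is alkylated with plain allyl iodide in excess, the best-behaved electrophile for it, to give (4S)-4-benzyl-3-[(2R)-2-(benzyloxy)pent-4-enoyl]-1,3-oxazolidin-2-one F4.
- AlMe3 and MeONHMe·HCl give (2R)-2-(benzyloxy)-N-methoxy-N-methylpent-4-enamide F5.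
- Reagent 22 gives (4R)-4-(benzyloxy)dec-1-en-5-one F6.
- Cross metathesis of 10 with F6 (3 equiv, second-generation Grubbs catalyst (H2IMes)(PCy3)Cl2Ru=CHPh, 1,4-benzoquinone, CH2Cl2, 40 °C) closes C4=C5 directly and gives 24. Some Z isomer forms, which does not matter because the alkene is hydrogenated later.

Steps 6-8 fall away in this fallback. The price is a statistical mixture whose homodimers are separated and recycled.

**Step 15, global hydrogenation.** Palladium can walk the double bond next to C2 or C7 and then cleave the allylic C-O bond. The secondary alkyl benzyl ether may also lag behind the aryl ones, and long exposure could reduce the ketone. The fallback sets out from 26 and comes back at 27. Diimide made from KO2CN=NCO2K and AcOH (MeOH/pyridine, rt) saturates the alkene without isomerisation and gives (2R,7R)-7-(benzyloxy)-1-[3,5-bis(benzyloxy)phenyl]-8-oxotridecan-2-yl acetate F7. BCl3 with pentamethylbenzene as cation scavenger (CH2Cl2, -78 °C, MeOH quench) then removes all three benzyl groups non-reductively and gives 27.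

## Further compounds

F1 | step 4 | 1-allyl-3,5-bis(benzyloxy)benzene | C=CCc1cc(OCc2ccccc2)cc(OCc2ccccc2)c1
F2 | step 4 | racemic 2-[3,5-bis(benzyloxy)benzyl]oxirane | C1OC1Cc1cc(OCc2ccccc2)cc(OCc2ccccc2)c1
F3 | step 4 | (S)-2-[3,5-bis(benzyloxy)benzyl]oxirane | C1O[C@H]1Cc1cc(OCc2ccccc2)cc(OCc2ccccc2)c1
F4 | step 10 | (4S)-4-benzyl-3-[(2R)-2-(benzyloxy)pent-4-enoyl]-1,3-oxazolidin-2-one | O=C1OC[C@H](Cc2ccccc2)N1C(=O)[C@H](OCc1ccccc1)CC=C
F5 | step 10 | (2R)-2-(benzyloxy)-N-methoxy-N-methylpent-4-enamide | CON(C)C(=O)[C@H](OCc1ccccc1)CC=C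
F6 | step 10 | (4R)-4-(benzyloxy)dec-1-en-5-one | CCCCCC(=O)[C@H](OCc1ccccc1)CC=C
F7 | step 15 | (2R,7R)-7-(benzyloxy)-1-[3,5-bis(benzyloxy)phenyl]-8-oxotridecan-2-yl acetate | CCCCCC(=O)[C@H](OCc1ccccc1)CCCC[C@H](Cc1cc(OCc2ccccc2)cc(OCc2ccccc2)c1)OC(C)=O
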